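**Assumption:** atom labels C1–C21 follow geldanamycin numbering (C1 lactam carbonyl, C15 benzylic CH2, C17 phenol carbon, C20 N-bearing arene carbon); the given SMILES is read as 2E,6S,7S,8E,10S,11R,12S,14R.

## Retrosynthetic overview

1. The benzene ring is bought; the only ring made is the 19-membered lactam, closed late by copper-mediated intramolecular aryl C–N amidation (N–C20, aryl bromide + primary enamide). Carbamate C–O formation and desilylation follow.
2. C7–C8: an alkenylzinc (hydrozirconation of an internal alkyne, Zr-to-Zn) adds to an α-methoxy aldehyde under chelation control (sets C7 and the 8E olefin).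
3. Both methoxy stereocentres (C6 and C12) come from one proposed C–O bond-forming reaction: enantioselective anodic α-methoxylation of aldehydes through enamine radical cations.
4. C10–C11: allenylstannane SE2′ addition (sets C10 and C11). C14: chiral-pool bromo ester joined to the arene by Negishi coupling. C2=C3: Wittig reaction on glutaraldehyde.

## Route

**Western aldehyde**

Step 1
Reactants: 1 glutaraldehyde (pentanedial); 2 ethyl 2-(triphenyl-λ5-phosphanylidene)propanoate
Product: 3 ethyl (2E)-2-methyl-7-oxohept-2-enoate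
Conditions: 1 (3 equiv, 50% aq.), CH2Cl2, 25 °C
Reagents that add atoms: none
Why: Wittig olefination with a stabilised α-methyl ylide gives the (E)-trisubstituted enoate (>95:5), and the excess of dialdehyde suppresses double olefination.

Step 2
Reactants: 3 ethyl (2E)-2-methyl-7-oxohept-2-enoate
Product: 4 ethyl (2E,6S)-6-methoxy-2-methyl-7-oxohept-2-enoate
Conditions: (2S,5S)-5-benzyl-2-tert-butyl-3-methylimidazolidin-4-one·CF3CO2H (20 mol%), MeOH (10 equiv), H2O (2 equiv), n-Bu4NBF4, MeCN, −20 °C, undivided cell, carbon-felt anode, Pt cathode, constant current, 2.2 F/mol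
Reagents that add atoms: methanol CO
Why: Proposed new method: the imidazolidinone forms the (E)-enamine of 3, which is oxidised at the anode at low potential to its three-π-electron radical cation; methanol adds to the α-carbon on the face not shielded by the benzyl group, the α-amino radical is oxidised again, and hydrolysis of the α-methoxy iminium ion releases (6S)-4, whose α,α-disubstituted centre no longer forms an enamine (no racemisation), while protons are reduced to H2 at the cathode; the closest known reaction types are SOMO-activated enantioselective α-chlorination (chloride trapping) and α-oxyamination of aldehydes with this catalyst class and the racemic anodic α-methoxylation of preformed enamines and enol ethers in methanol (Shono-type oxidation).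

**Allenylstannane**

Step 3
Reactants: 5 pent-3-yn-2-one
Product: 6 (2S)-pent-3-yn-2-ol
Conditions: RuCl[(S,S)-TsDPEN](p-cymene) (0.5 mol%), KOH (1.2 mol%), i-PrOH, 25 °C
Reagents that add atoms: none
Why: Noyori asymmetric transfer hydrogenation, in which the alkynyl group takes the place of the aryl group in the six-membered transition state so that the (S,S)-catalyst delivers the (S)-propargylic alcohol (≥95% ee expected).

Step 4
Reactants: 6 (2S)-pent-3-yn-2-ol
Product: 7 (2S)-pent-3-yn-2-yl methanesulfonate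
Conditions: MsCl, Et3N, CH2Cl2, −78 → 0 °C
Reagents that add atoms: methanesulfonyl chloride CS(=O)(=O)Cl
Why: O-sulfonylation activates the propargylic position without touching the stereocentre.

Step 5
Reactants: 7 (2S)-pent-3-yn-2-yl methanesulfonate
Product: 8 (M)-tributyl(penta-2,3-dien-2-yl)stannane
Conditions: Bu3SnH, LiN(i-Pr)2, THF, 0 °C; CuBr·SMe2, −78 °C; then 7, −78 °C
Reagents that add atoms: tributyltin hydride CCCC[SnH](CCCC)CCCC
Why: anti-SN2′ displacement of the mesylate by the stannylcopper reagent converts the (S) centre into the (M) allene axis with high fidelity (Marshall-type allenylstannane synthesis).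

**Eastern aldehyde**

Step 6
Reactants: 9 4-bromo-2-iodophenol
Product: 10 (4-bromo-2-iodophenoxy)tri(propan-2-yl)silane
Conditions: i-Pr3SiCl, imidazole, DMF, 25 °C
Reagents that add atoms: chlorotriisopropylsilane CC(C)[Si](Cl)(C(C)C)C(C)C
Why: phenol silylation; the bulky triisopropylsilyl ether survives the later organometallic steps, aminolysis and copper amidation and is removed together with the C11 silyl ether at the end.

Step 7
Reactants: 10 (4-bromo-2-iodophenoxy)tri(propan-2-yl)silane; 11 methyl (2S)-3-bromo-2-methylpropanoate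
Product: 13 methyl (2R)-3-{5-bromo-2-[tri(propan-2-yl)silyloxy]phenyl}-2-methylpropanoate, via alkylzinc bromide 12 (not isolated)
Conditions: 11, Zn dust, I2 (5 mol%), DMA, 70 °C; then 10, Pd2(dba)3 (2.5 mol%), P(o-tol)3 (10 mol%), 40 °C
Reagents that add atoms: none
Why: Negishi coupling: zinc inserts into the primary C–Br bond, zerovalent palladium adds to C–I far faster than to C–Br, and the chiral-pool centre (future C14, β to zinc) is not touched (the descriptor changes from S to R only through priorities).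

Step 8
Reactants: 13 methyl (2R)-3-{5-bromo-2-[tri(propan-2-yl)silyloxy]phenyl}-2-methylpropanoate
Product: 14 (2R)-3-{5-bromo-2-[tri(propan-2-yl)silyloxy]phenyl}-2-methylpropanal
Conditions: i-Bu2AlH (1.1 equiv), CH2Cl2, −78 °C; aq. potassium sodium tartrate
Reagents that add atoms: none
Why: partial ester reduction stops at the tetrahedral aluminium hemiacetal at −78 °C and gives the aldehyde on work-up; the aldehyde is used at once to avoid α-epimerisation.

Step 9
Reactants: 14 (2R)-3-{5-bromo-2-[tri(propan-2-yl)silyloxy]phenyl}-2-methylpropanal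
Product: 15 {4-bromo-2-[(2R)-2-methylbut-3-en-1-yl]phenoxy}tri(propan-2-yl)silane
Conditions: Ph3PCH3Br, KN(SiMe3)2, THF, 0 °C; then 14, −78 → 0 °C
Reagents that add atoms: methyltriphenylphosphonium bromide C[P+](c1ccccc1)(c1ccccc1)c1ccccc1.[Br-]
Why: Wittig methylenation with the non-stabilised ylide at low temperature is faster than enolisation of the α-branched aldehyde, so the stereocentre is kept.

Step 10
Reactants: 15 {4-bromo-2-[(2R)-2-methylbut-3-en-1-yl]phenoxy}tri(propan-2-yl)silane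
Product: 16 (4S)-5-{5-bromo-2-[tri(propan-2-yl)silyloxy]phenyl}-4-methylpentanal
Conditions: Rh(acac)(CO)2 (1 mol%), Xantphos (2 mol%), CO/H2 (1:1, 10 bar), toluene, 70 °C
Reagents that add atoms: carbon monoxide [C-]#[O+]
Why: linear-selective rhodium-catalysed hydroformylation; the wide-bite-angle diphosphine and the allylic branch direct the formyl group to the terminal carbon, and the stereocentre is untouched (S only by priority change).

Step 11
Reactants: 16 (4S)-5-{5-bromo-2-[tri(propan-2-yl)silyloxy]phenyl}-4-methylpentanal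
Product: 17 (2S,4R)-5-{5-bromo-2-[tri(propan-2-yl)silyloxy]phenyl}-2-methoxy-4-methylpentanal
Conditions: (2S,5S)-5-benzyl-2-tert-butyl-3-methylimidazolidin-4-one·CF3CO2H (20 mol%), MeOH (10 equiv), H2O (2 equiv), n-Bu4NBF4, MeCN, −20 °C, undivided cell, carbon-felt anode, Pt cathode, constant current, 2.2 F/mol
Reagents that add atoms: methanol CO
Why: Proposed new method: as in step 2, anodic oxidation of the catalyst-bound enamine gives a radical cation that methanol traps on the face away from the benzyl group, setting C12 (S) under catalyst control independent of the remote C14 centre; the enamine oxidises about 1 V below the bromo(silyloxy)arene and the free ring positions near the chain are not activated for radical-cation arylation; the closest known reaction types are SOMO-activated α-chlorination and α-oxyamination of aldehydes and Shono-type anodic α-methoxylation of enamines.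

Step 12
Reactants: 17 (2S,4R)-5-{5-bromo-2-[tri(propan-2-yl)silyloxy]phenyl}-2-methoxy-4-methylpentanal; 8 (M)-tributyl(penta-2,3-dien-2-yl)stannane
Product: 18 (4S,5R,6S,8R)-9-{5-bromo-2-[tri(propan-2-yl)silyloxy]phenyl}-6-methoxy-4,8-dimethylnon-2-yn-5-ol
Conditions: 8 (1.3 equiv), BF3·OEt2 (1.5 equiv), CH2Cl2, −78 °C
Reagents that add atoms: none
Why: Marshall-type Lewis-acid-promoted SE2′ addition through an open transition state: anti-SE2′ transfers the allene axis to C10 (S), the syn topicity fixes C11 (R), and this coincides with Felkin–Anh attack on the non-chelated α-methoxy aldehyde (matched, syn,anti triad).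

Step 13
Reactants: 18 (4S,5R,6S,8R)-9-{5-bromo-2-[tri(propan-2-yl)silyloxy]phenyl}-6-methoxy-4,8-dimethylnon-2-yn-5-ol
Product: 19 tert-butyl{[(4S,5R,6S,8R)-9-{5-bromo-2-[tri(propan-2-yl)silyloxy]phenyl}-6-methoxy-4,8-dimethylnon-2-yn-5-yl]oxy}dimethylsilane
Conditions: t-BuMe2SiOTf, 2,6-lutidine, CH2Cl2, −78 → 0 °C
Reagents that add atoms: tert-butyldimethylsilyl trifluoromethanesulfonate CC(C)(C)[Si](C)(C)OS(=O)(=O)C(F)(F)F
Why: silylation of the hindered C11 hydroxyl with the silyl triflate, so that later only the C7 hydroxyl is free for carbamoylation.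

**Fragment union and endgame**

Step 14
Reactants: 19 tert-butyl{[(4S,5R,6S,8R)-9-{5-bromo-2-[tri(propan-2-yl)silyloxy]phenyl}-6-methoxy-4,8-dimethylnon-2-yn-5-yl]oxy}dimethylsilane; 4 ethyl (2E,6S)-6-methoxy-2-methyl-7-oxohept-2-enoate
Product: 22 ethyl (2E,6S,7S,8E,10S,11R,12S,14R)-15-{5-bromo-2-[tri(propan-2-yl)silyloxy]phenyl}-11-[tert-butyl(dimethyl)silyloxy]-7-hydroxy-6,12-dimethoxy-2,8,10,14-tetramethylpentadeca-2,8-dienoate, via alkenylzirconocene chloride 20 (not isolated), via alkenylmethylzinc 21 (not isolated)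
Conditions: Cp2Zr(H)Cl (1.5 equiv), CH2Cl2, 25 → 40 °C; Me2Zn (1.5 equiv), toluene, −65 °C; then 4 (1.5 equiv), −65 → 0 °C; aq. NH4Cl
Reagents that add atoms: none
Why: syn-hydrozirconation places zirconium on the less hindered methyl-bearing alkyne carbon (fixing 8E), Zr-to-Zn transmetalation gives an alkenylzinc that adds only to the aldehyde, and the zinc chelate with the α-methoxy group (Cram-chelate model) sets C7 (S), syn to C6.

Step 15
Reactants: 22 ethyl (2E,6S,7S,8E,10S,11R,12S,14R)-15-{5-bromo-2-[tri(propan-2-yl)silyloxy]phenyl}-11-[tert-butyl(dimethyl)silyloxy]-7-hydroxy-6,12-dimethoxy-2,8,10,14-tetramethylpentadeca-2,8-dienoate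
Product: 23 (2E,6S,7S,8E,10S,11R,12S,14R)-15-{5-bromo-2-[tri(propan-2-yl)silyloxy]phenyl}-11-[tert-butyl(dimethyl)silyloxy]-7-hydroxy-6,12-dimethoxy-2,8,10,14-tetramethylpentadeca-2,8-dienamide
Conditions: AlMe3 (6 equiv), NH4Cl (6 equiv), toluene, 0 → 50 °C; aq. potassium sodium tartrate
Reagents that add atoms: ammonium chloride [NH4+].[Cl-]
Why: Weinreb-type aminolysis with the aluminium amide converts the conjugated ester directly into the primary amide; silyl ethers, the aryl bromide and the C7 hydroxyl (held as an aluminium alkoxide) are tolerated.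

Step 16
Reactants: 23 (2E,6S,7S,8E,10S,11R,12S,14R)-15-{5-bromo-2-[tri(propan-2-yl)silyloxy]phenyl}-11-[tert-butyl(dimethyl)silyloxy]-7-hydroxy-6,12-dimethoxy-2,8,10,14-tetramethylpentadeca-2,8-dienamide
Product: 24 19-membered macrolactam (2E,6S,7S,8E,10S,11R,12S,14R)-11-O-TBS-17-O-TIPS-7-O-descarbamoyl-CNP0544610.1
Conditions: CuI (1.0 equiv), N,N′-dimethylethylenediamine (3 equiv), K2CO3 (3 equiv), toluene (0.003 M), 100 °C
Reagents that add atoms: none
Why: Goldberg-type N-arylation of the primary amide by the aryl bromide with monovalent copper and a diamine ligand under high dilution forms the N–C20 bond and the 19-membered ring; amide N-arylation is far faster than O-arylation of the secondary alcohol under these conditions, and no stereocentre is affected.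

Step 17
Reactants: 24 19-membered macrolactam (2E,6S,7S,8E,10S,11R,12S,14R)-11-O-TBS-17-O-TIPS-7-O-descarbamoyl-CNP0544610.1
Product: 26 11-O-TBS-17-O-TIPS-protected CNP0544610.1, via N-trichloroacetyl carbamate 25 (not isolated)
Conditions: Cl3CC(O)NCO (1.3 equiv), CH2Cl2, 0 °C; then neutral Al2O3, 25 °C
Reagents that add atoms: trichloroacetyl isocyanate O=C=NC(=O)C(Cl)(Cl)Cl
Why: carbamoylation of the only free hydroxyl (C7) with the highly electrophilic acyl isocyanate, then mild hydrolytic loss of the trichloroacetyl group on alumina; configuration at C7 is retained.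

Step 18
Reactants: 26 11-O-TBS-17-O-TIPS-protected CNP0544610.1
Product: 27 CNP0544610.1
Conditions: HF·pyridine, pyridine, THF, 0 → 25 °C
Reagents that add atoms: none
Why: fluoride-driven cleavage of both silyl ethers (Si–F bond strength) under buffered conditions that leave the allylic carbamate, the enamide and the p-amidophenol intact.

## Compound list

1 | glutaraldehyde (pentanedial) | O=CCCCC=O | starting material
2 | ethyl 2-(triphenyl-λ5-phosphanylidene)propanoate | CCOC(=O)C(C)=P(c1ccccc1)(c1ccccc1)c1ccccc1 | starting material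
3 | ethyl (2E)-2-methyl-7-oxohept-2-enoate | CCOC(=O)/C(C)=C/CCCC=O | intermediate
4 | ethyl (2E,6S)-6-methoxy-2-methyl-7-oxohept-2-enoate | CCOC(=O)/C(C)=C/CC[C@H](OC)C=O | intermediate
5 | pent-3-yn-2-one | CC#CC(C)=O | starting material
6 | (2S)-pent-3-yn-2-ol | C[C@H](O)C#CC | intermediate
7 | (2S)-pent-3-yn-2-yl methanesulfonate | C[C@H](OS(C)(=O)=O)C#CC | intermediate
8 | (M)-tributyl(penta-2,3-dien-2-yl)stannane | CC([Sn](CCCC)(CCCC)CCCC)=[C@@]=C([H])C | intermediate
9 | 4-bromo-2-iodophenol | Oc1ccc(Br)cc1I | starting material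
10 | (4-bromo-2-iodophenoxy)tri(propan-2-yl)silane | CC(C)[Si](Oc1ccc(Br)cc1I)(C(C)C)C(C)C | intermediate
11 | methyl (2S)-3-bromo-2-methylpropanoate | COC(=O)[C@H](C)CBr | starting material
12 | bromo[(2S)-3-methoxy-2-methyl-3-oxopropyl]zinc | COC(=O)[C@H](C)C[Zn]Br | intermediate
13 | methyl (2R)-3-{5-bromo-2-[tri(propan-2-yl)silyloxy]phenyl}-2-methylpropanoate | COC(=O)[C@H](C)Cc1cc(Br)ccc1O[Si](C(C)C)(C(C)C)C(C)C | intermediate
14 | (2R)-3-{5-bromo-2-[tri(propan-2-yl)silyloxy]phenyl}-2-methylpropanal | O=C[C@H](C)Cc1cc(Br)ccc1O[Si](C(C)C)(C(C)C)C(C)C | intermediate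
15 | {4-bromo-2-[(2R)-2-methylbut-3-en-1-yl]phenoxy}tri(propan-2-yl)silane | C=C[C@H](C)Cc1cc(Br)ccc1O[Si](C(C)C)(C(C)C)C(C)C | intermediate
16 | (4S)-5-{5-bromo-2-[tri(propan-2-yl)silyloxy]phenyl}-4-methylpentanal | O=CCC[C@H](C)Cc1cc(Br)ccc1O[Si](C(C)C)(C(C)C)C(C)C | intermediate
17 | (2S,4R)-5-{5-bromo-2-[tri(propan-2-yl)silyloxy]phenyl}-2-methoxy-4-methylpentanal | O=C[C@@H](OC)C[C@H](C)Cc1cc(Br)ccc1O[Si](C(C)C)(C(C)C)C(C)C | intermediate
18 | (4S,5R,6S,8R)-9-{5-bromo-2-[tri(propan-2-yl)silyloxy]phenyl}-6-methoxy-4,8-dimethylnon-2-yn-5-ol | CC#C[C@H](C)[C@@H](O)[C@@H](OC)C[C@H](C)Cc1cc(Br)ccc1O[Si](C(C)C)(C(C)C)C(C)C | intermediate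
19 | tert-butyl{[(4S,5R,6S,8R)-9-{5-bromo-2-[tri(propan-2-yl)silyloxy]phenyl}-6-methoxy-4,8-dimethylnon-2-yn-5-yl]oxy}dimethylsilane | CC#C[C@H](C)[C@@H](O[Si](C)(C)C(C)(C)C)[C@@H](OC)C[C@H](C)Cc1cc(Br)ccc1O[Si](C(C)C)(C(C)C)C(C)C | intermediate
20 | (E)-alkenylzirconocene chloride from 19 (Zr on C8, drawn with η1-cyclopentadienyl groups) | C/C(=C\[C@H](C)[C@@H](O[Si](C)(C)C(C)(C)C)[C@@H](OC)C[C@H](C)Cc1cc(Br)ccc1O[Si](C(C)C)(C(C)C)C(C)C)[Zr](Cl)(C1C=CC=C1)C1C=CC=C1 | intermediate
21 | (E)-alkenyl(methyl)zinc from 20 (Zn on C8) | C/C(=C\[C@H](C)[C@@H](O[Si](C)(C)C(C)(C)C)[C@@H](OC)C[C@H](C)Cc1cc(Br)ccc1O[Si](C(C)C)(C(C)C)C(C)C)[Zn]C | intermediate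
22 | ethyl (2E,6S,7S,8E,10S,11R,12S,14R)-15-{5-bromo-2-[tri(propan-2-yl)silyloxy]phenyl}-11-[tert-butyl(dimethyl)silyloxy]-7-hydroxy-6,12-dimethoxy-2,8,10,14-tetramethylpentadeca-2,8-dienoate | CCOC(=O)/C(C)=C/CC[C@H](OC)[C@@H](O)/C(C)=C/[C@H](C)[C@@H](O[Si](C)(C)C(C)(C)C)[C@@H](OC)C[C@H](C)Cc1cc(Br)ccc1O[Si](C(C)C)(C(C)C)C(C)C | intermediate
23 | (2E,6S,7S,8E,10S,11R,12S,14R)-15-{5-bromo-2-[tri(propan-2-yl)silyloxy]phenyl}-11-[tert-butyl(dimethyl)silyloxy]-7-hydroxy-6,12-dimethoxy-2,8,10,14-tetramethylpentadeca-2,8-dienamide | NC(=O)/C(C)=C/CC[C@H](OC)[C@@H](O)/C(C)=C/[C@H](C)[C@@H](O[Si](C)(C)C(C)(C)C)[C@@H](OC)C[C@H](C)Cc1cc(Br)ccc1O[Si](C(C)C)(C(C)C)C(C)C | intermediate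
24 | 19-membered macrolactam: target skeleton with free 7-OH, 11-O-tert-butyldimethylsilyl, 17-O-triisopropylsilyl (2E,6S,7S,8E,10S,11R,12S,14R) | N1C(=O)/C(C)=C/CC[C@H](OC)[C@@H](O)/C(C)=C/[C@H](C)[C@@H](O[Si](C)(C)C(C)(C)C)[C@@H](OC)C[C@H](C)Cc2cc1ccc2O[Si](C(C)C)(C(C)C)C(C)C | intermediate
25 | 7-O-[(trichloroacetyl)carbamoyl] derivative of 24 | N1C(=O)/C(C)=C/CC[C@H](OC)[C@@H](OC(=O)NC(=O)C(Cl)(Cl)Cl)/C(C)=C/[C@H](C)[C@@H](O[Si](C)(C)C(C)(C)C)[C@@H](OC)C[C@H](C)Cc2cc1ccc2O[Si](C(C)C)(C(C)C)C(C)C | intermediate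
26 | 11-O-tert-butyldimethylsilyl-17-O-triisopropylsilyl ether of CNP0544610.1 (7-O-carbamate) | N1C(=O)/C(C)=C/CC[C@H](OC)[C@@H](OC(N)=O)/C(C)=C/[C@H](C)[C@@H](O[Si](C)(C)C(C)(C)C)[C@@H](OC)C[C@H](C)Cc2cc1ccc2O[Si](C(C)C)(C(C)C)C(C)C | intermediate
27 | CNP0544610.1: 19-membered benzenoid ansamycin lactam, 7-O-carbamoyl, 11-OH, 17-OH, 6,12-di-OMe (2E,6S,7S,8E,10S,11R,12S,14R) | CO[C@H]1C[C@H](C)Cc2cc(ccc2O)NC(=O)/C(C)=C/CC[C@H](OC)[C@@H](OC(N)=O)/C(C)=C/[C@H](C)[C@H]1O | target

## Step count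

Total: 18 steps. Longest linear sequence: 13 steps (steps 6–18, from 4-bromo-2-iodophenol 9).

## Three steps most likely to fail

**Step 2 (proposed α-methoxylation, western aldehyde).** Risks are low enantioselectivity, competing dehydrogenation of the enamine, or acetal formation; the facial sense (predicted S from attack anti to the benzyl group) must be confirmed on a model and the (2R,5R)-catalyst used if it is reversed. The fallback is known chemistry, sets out from 3 and comes back at 4. D-Proline (20 mol%) and nitrosobenzene in CHCl3 at 4 °C give ethyl (2E,6S)-2-methyl-7-oxo-6-[(phenylamino)oxy]hept-2-enoate F1, which is reduced in the same flask with NaBH4 in EtOH to ethyl (2E,6S)-7-hydroxy-2-methyl-6-[(phenylamino)oxy]hept-2-enoate F2. Zinc dust in AcOH cleaves the N–O bond to ethyl (2E,6S)-6,7-dihydroxy-2-methylhept-2-enoate F3. t-BuMe2SiCl and imidazole silylate the primary hydroxyl to ethyl (2E,6S)-7-[tert-butyl(dimethyl)silyloxy]-6-hydroxy-2-methylhept-2-enoate F4. MeOTf with 2,6-di-tert-butylpyridine gives ethyl (2E,6S)-7-[tert-butyl(dimethyl)silyloxy]-6-methoxy-2-methylhept-2-enoate F5. HF·pyridine frees ethyl (2E,6S)-7-hydroxy-6-methoxy-2-methylhept-2-enoate F6, and Dess–Martin periodinane oxidises it to 4.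

**Step 11 (proposed α-methoxylation, eastern aldehyde).** The same risks apply, plus possible attack of the radical cation on the arene. The fallback is the same known sequence, sets out from 16 and comes back at 17. D-Proline and nitrosobenzene give (2S,4R)-5-{5-bromo-2-[tri(propan-2-yl)silyloxy]phenyl}-4-methyl-2-[(phenylamino)oxy]pentanal F7, reduced in the flask with NaBH4 to (2S,4R)-5-{5-bromo-2-[tri(propan-2-yl)silyloxy]phenyl}-4-methyl-2-[(phenylamino)oxy]pentan-1-ol F8. Zinc dust in AcOH gives (2S,4R)-5-{5-bromo-2-[tri(propan-2-yl)silyloxy]phenyl}-4-methylpentane-1,2-diol F9. t-BuMe2SiCl and imidazole give (2S,4R)-5-{5-bromo-2-[tri(propan-2-yl)silyloxy]phenyl}-1-[tert-butyl(dimethyl)silyloxy]-4-methylpentan-2-ol F10. MeOTf with 2,6-di-tert-butylpyridine gives tert-butyl{[(2S,4R)-5-{5-bromo-2-[tri(propan-2-yl)silyloxy]phenyl}-2-methoxy-4-methylpentyl]oxy}dimethylsilane F11. Camphorsulfonic acid in MeOH removes only the primary alkyl silyl ether to give (2S,4R)-5-{5-bromo-2-[tri(propan-2-yl)silyloxy]phenyl}-2-methoxy-4-methylpentan-1-ol F12, and Dess–Martin periodinane oxidises it to 17.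

**Step 14 (hydrozirconation / zinc addition).** Risks are incomplete regiocontrol in the hydrozirconation and a modest chelation-controlled ratio at C7. The fallback sets out from 19 (through 20) and 4 and comes back at 22. Quenching 20 with I2 gives tert-butyl{[(2E,4S,5R,6S,8R)-9-{5-bromo-2-[tri(propan-2-yl)silyloxy]phenyl}-2-iodo-6-methoxy-4,8-dimethylnon-2-en-5-yl]oxy}dimethylsilane F13. Nozaki–Hiyama–Kishi coupling of F13 with 4 (CrCl2, NiCl2 1 mol%, DMSO) gives 22 together with its C7 epimer ethyl (2E,6S,7R,8E,10S,11R,12S,14R)-15-{5-bromo-2-[tri(propan-2-yl)silyloxy]phenyl}-11-[tert-butyl(dimethyl)silyloxy]-7-hydroxy-6,12-dimethoxy-2,8,10,14-tetramethylpentadeca-2,8-dienoate F14. The mixture is oxidised with Dess–Martin periodinane to the enone ethyl (2E,6S,8E,10S,11R,12S,14R)-15-{5-bromo-2-[tri(propan-2-yl)silyloxy]phenyl}-11-[tert-butyl(dimethyl)silyloxy]-6,12-dimethoxy-2,8,10,14-tetramethyl-7-oxopentadeca-2,8-dienoate F15. Reagent-controlled 1,2-reduction with (S)-2-methyl-CBS-oxazaborolidine and BH3·SMe2 (alkenyl as the large group) returns 22.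

## Further compounds

F1 | step 2 | ethyl (2E,6S)-2-methyl-7-oxo-6-[(phenylamino)oxy]hept-2-enoate | CCOC(=O)/C(C)=C/CC[C@H](ONc1ccccc1)C=O
F2 | step 2 | ethyl (2E,6S)-7-hydroxy-2-methyl-6-[(phenylamino)oxy]hept-2-enoate | CCOC(=O)/C(C)=C/CC[C@H](ONc1ccccc1)CO
F3 | step 2 | ethyl (2E,6S)-6,7-dihydroxy-2-methylhept-2-enoate | CCOC(=O)/C(C)=C/CC[C@H](O)CO
F4 | step 2 | ethyl (2E,6S)-7-[tert-butyl(dimethyl)silyloxy]-6-hydroxy-2-methylhept-2-enoate | CCOC(=O)/C(C)=C/CC[C@H](O)CO[Si](C)(C)C(C)(C)C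
F5 | step 2 | ethyl (2E,6S)-7-[tert-butyl(dimethyl)silyloxy]-6-methoxy-2-methylhept-2-enoate | CCOC(=O)/C(C)=C/CC[C@H](OC)CO[Si](C)(C)C(C)(C)C
F6 | step 2 | ethyl (2E,6S)-7-hydroxy-6-methoxy-2-methylhept-2-enoate | CCOC(=O)/C(C)=C/CC[C@H](OC)CO
F7 | step 11 | (2S,4R)-5-{5-bromo-2-[tri(propan-2-yl)silyloxy]phenyl}-4-methyl-2-[(phenylamino)oxy]pentanal | O=C[C@@H](ONc1ccccc1)C[C@H](C)Cc1cc(Br)ccc1O[Si](C(C)C)(C(C)C)C(C)C
F8 | step 11 | (2S,4R)-5-{5-bromo-2-[tri(propan-2-yl)silyloxy]phenyl}-4-methyl-2-[(phenylamino)oxy]pentan-1-ol | OC[C@@H](ONc1ccccc1)C[C@H](C)Cc1cc(Br)ccc1O[Si](C(C)C)(C(C)C)C(C)C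
F9 | step 11 | (2S,4R)-5-{5-bromo-2-[tri(propan-2-yl)silyloxy]phenyl}-4-methylpentane-1,2-diol | OC[C@@H](O)C[C@H](C)Cc1cc(Br)ccc1O[Si](C(C)C)(C(C)C)C(C)C
F10 | step 11 | (2S,4R)-5-{5-bromo-2-[tri(propan-2-yl)silyloxy]phenyl}-1-[tert-butyl(dimethyl)silyloxy]-4-methylpentan-2-ol | CC(C)(C)[Si](C)(C)OC[C@@H](O)C[C@H](C)Cc1cc(Br)ccc1O[Si](C(C)C)(C(C)C)C(C)C
F11 | step 11 | tert-butyl{[(2S,4R)-5-{5-bromo-2-[tri(propan-2-yl)silyloxy]phenyl}-2-methoxy-4-methylpentyl]oxy}dimethylsilane | CC(C)(C)[Si](C)(C)OC[C@@H](OC)C[C@H](C)Cc1cc(Br)ccc1O[Si](C(C)C)(C(C)C)C(C)C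
F12 | step 11 | (2S,4R)-5-{5-bromo-2-[tri(propan-2-yl)silyloxy]phenyl}-2-methoxy-4-methylpentan-1-ol | OC[C@@H](OC)C[C@H](C)Cc1cc(Br)ccc1O[Si](C(C)C)(C(C)C)C(C)C
F13 | step 14 | tert-butyl{[(2E,4S,5R,6S,8R)-9-{5-bromo-2-[tri(propan-2-yl)silyloxy]phenyl}-2-iodo-6-methoxy-4,8-dimethylnon-2-en-5-yl]oxy}dimethylsilane | C/C(I)=C\[C@H](C)[C@@H](O[Si](C)(C)C(C)(C)C)[C@@H](OC)C[C@H](C)Cc1cc(Br)ccc1O[Si](C(C)C)(C(C)C)C(C)C
F14 | step 14 | ethyl (2E,6S,7R,8E,10S,11R,12S,14R)-15-{5-bromo-2-[tri(propan-2-yl)silyloxy]phenyl}-11-[tert-butyl(dimethyl)silyloxy]-7-hydroxy-6,12-dimethoxy-2,8,10,14-tetramethylpentadeca-2,8-dienoate | CCOC(=O)/C(C)=C/CC[C@H](OC)[C@H](O)/C(C)=C/[C@H](C)[C@@H](O[Si](C)(C)C(C)(C)C)[C@@H](OC)C[C@H](C)Cc1cc(Br)ccc1O[Si](C(C)C)(C(C)C)C(C)C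
F15 | step 14 | ethyl (2E,6S,8E,10S,11R,12S,14R)-15-{5-bromo-2-[tri(propan-2-yl)silyloxy]phenyl}-11-[tert-butyl(dimethyl)silyloxy]-6,12-dimethoxy-2,8,10,14-tetramethyl-7-oxopentadeca-2,8-dienoate | CCOC(=O)/C(C)=C/CC[C@H](OC)C(=O)/C(C)=C/[C@H](C)[C@@H](O[Si](C)(C)C(C)(C)C)[C@@H](OC)C[C@H](C)Cc1cc(Br)ccc1O[Si](C(C)C)(C(C)C)C(C)C
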